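## Structural features

The target is a melampolide-type germacranolide: a cyclodeca-1(10),4-diene (C1–C10) whose C1=C10 bond is Z and whose C4=C5 bond is E, each alkene carrying a methyl group (C14 on C10, C15 on C4). A five-membered α-methylene lactone (O–C6, C7, C11, C12, with exocyclic C11=C13) is fused across C6–C7. C6, C7, C8 and C9 form an unbroken row of four oxygen-bearing stereocentres: the allylic lactone oxygen at C6, a tertiary hydroxyl at C7 (the carbon that also carries C11), the angelate at C8 and an allylic hydroxyl at C9. The fragile parts are the (Z)-2-methylbut-2-enoate (it isomerises to the tiglate and can migrate to a neighbouring hydroxyl), the Michael-accepting methylene lactone, the allylic C6–O and C9–O bonds, and the 1,5-diene, which cyclises across the ring under acid. The real difficulty is a medium ring that holds one Z and one E trisubstituted alkene next to four contiguous oxygenated centres, one of them quaternary; none of these can be controlled reliably on a flexible ten-membered ring. The key step uses the fact that C5 and C10 face each other across the ring. Joining them gives a cis-fused decalin (ring A: C1–C5 and C10; ring B: C5–C10) in which C6–C9 sit on a rigid cyclohexane. Both alkenes are then latent in a C4–B bond and a C1–O sulfonate bond, each anti-periplanar to C5–C10.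

## Logic of the disconnections

32 to 31 to 30. The O–Si bond at C9 is cut last. Then C11–C12 and C12–O(C6) are cut together, which turns the methylene lactone into an ethynyl group, carbon monoxide and the C6 hydroxyl. A terminal alkyne survives the whole sequence, whereas an acrylate would not survive methoxide. The forward carbonylation must choose the C6 hydroxyl; this is secured because C8 is already acylated, C9 is silylated and closure through the tertiary C7 hydroxyl would give a four-membered ring.

30 to 29 to 27 and 28. The C6 O–Si bond and the C8 acyl–O bond are cut. Esterification is placed where the secondary C8 hydroxyl is the only reactive one (C7 is tertiary, C6 and C9 are masked). The demand is retention of the Z geometry of 28. No acetal has to be hydrolysed after the ring is opened, so the acid-sensitive diene never meets strong acid.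

27 to 24 (key). C5 and C10 are reconnected, and the C4=C5 and C1=C10 π bonds become a C4–B and a C1–OMs σ bond; the C7/C8 carbonate and the alkynyl silane are restored. The ten-membered ring becomes a cis-decalin, and two alkene geometries become the configurations of C1 and C4 plus a cis ring fusion. Forward, boron at C4 must lie on the face of the C10 methyl, the mesylate at C1 on the opposite face, and C5–H cis to the C10 methyl.

24 to 19 to 17 and 18. The sulfonate, the C2 methylene (from a C2 ketone) and the C4–B bond are removed, leading to a ring A enone (C2=O, C3=C4). The shorter-looking enone, C4=C5 conjugated to a C6 ketone, is rejected. It would make C5 an epimerisable centre, with the trans-fused epimer (which cannot give the Z alkene) expected to be favoured. It would also require boron at C4 and hydrogen at C5 both to arrive on the hindered methyl-bearing face. With the carbonyl at C2, C5 keeps the configuration from the cycloaddition and boron enters on the convex face. The demands are a silyl cap on the alkyne (boryl copper adds to terminal alkynes) and later removal of the C2 oxygen.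

17 to 14 to 12. The C9–O and C8–O bonds are traced to the C8=C9 alkene through a β-epoxide opened from the α face by a carbonate on the C7 oxygen; this gives the trans C8/C9 and cis C7/C8 relationships in one operation and leaves a carbonate that methoxide removes for free in the key step. The ring A enone is traced to the C2=C3 alkene by an ene reaction that removes the C4 hydrogen.

12 to 10 to 8 to 6 and 7. Protecting groups are removed, C6 is inverted through ketone 9 (reduction directed by the C7 hydroxyl), and the C7–alkyne bond is cut. The C7 ketone must be attacked on the convex face, anti to the C6 oxygen.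

6 to 4. The C7 ketone and C8=C9 alkene arise by carbonyl transposition from the vinylogous ester, so the C9 carbonyl of the adduct is spent as a leaving group and C7 is released at the ketone level for the acetylide.

4 to 2 and 3, 2 to 1. The C1–C10 and C4–C5 bonds are cut in a Diels–Alder sense. One step sets C1, C4, C5 and C10 and places all six ring B carbons. The Lewis acid must direct the silyloxy-bearing diene terminus to the methylated quinone carbon and control the absolute configuration.

## Other disconnections considered

Alternative 1: The lactone C6–O bond and the tertiary C7–O bond are cut together, leading to the ten-membered trienyl acid A2 (Z C6=C7, free C8 hydroxyl). Forward, VO(acac)2 with t-BuOOH would epoxidise C6=C7 on the face of the C8 hydroxyl, and the C12 acid would open the vinylic epoxide at C6 with inversion to give A1.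
- In its favour: C6 and C7 are set in one stereospecific operation from an alkene geometry and an existing carbinol, and no carbonylation is needed. On the C6/C7 pair this is better than the chosen plan, which spends an oxidation and a directed reduction on C6.
- Against it: A2 already contains the Z,E-cyclodecadiene, so the medium-ring problem is only postponed. The C8 hydroxyl is also homoallylic to C1=C10, so a second epoxidation can compete. The acid could open the vinyl epoxide in a conjugate sense at C4. The acrylic acid must be carried through ring formation.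
- Comparison: the chosen plan sets the ring geometry by a stereospecific fragmentation; this cascade controls only two centres. The step count after A2 is equal or lower, but the total depends on an unsolved route to A2.

Alternative 2: C5–C6 and C4–C15 are cut, leading to the open-chain ynal A4. Forward, Ni(cod)2 with an N-heterocyclic carbene would couple the aldehyde carbon with the terminal alkyne carbon while MeZnCl delivers methyl to C4, giving A3.
- In its favour: the ring, the E C4=C5 alkene (cis addition of methyl and C6 across the alkyne) and the C6 carbinol appear in one convergent step. In convergence and in bond economy of the ring-forming step it is better than the chosen plan.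
- Against it: a ten-membered ring is closed against entropy and transannular strain. The C6 configuration depends on induction from the quaternary C7 in a macrocyclic transition state. The Z C1=C10 alkene must be built beforehand in an open chain. The C11 side chain arrives at the alcohol oxidation level and still needs oxidation and lactonisation, and the acetal must be removed with acid on the diene.
- Comparison: geometry and C6 are catalyst- and conformation-dependent here, mechanism-dependent in the chosen plan. Step count is probably comparable or lower for this alternative.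

Alternative 3: C1–C2 is cut, leading to the open-chain dienyl Z vinyl iodide A6, assembled from a hexose of the chiral pool. Forward, 9-BBN would hydroborate the terminal C2=C3 alkene and PdCl2(dppf) would couple the alkylborane with the vinyl iodide to give A5.
- In its favour: absolute configuration comes from the chiral pool without asymmetric catalysis, which is better than the chosen plan on that point. The Z geometry is fixed in the iodide and retained. A5 is of the same type as the intermediate after the chosen key step, so the endgame is equal.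
- Against it: the terminal alkene is part of a 1,3-diene, so hydroboration regiochemistry is uncertain. A strained E,Z-cyclodeca-1,5-diene is closed by cross-coupling at high dilution. Building the quaternary alkynyl carbinol C7 on a sugar chain is long.
- Comparison: the chosen plan pays no macrocyclisation entropy and fixes both alkenes stereospecifically. This alternative is more modular but longer in its linear sequence.

Key step: step 18

Assumption: target numbering (C1–C15) is used for every intermediate; β is the face of the bicyclic intermediates that carries the C10 methyl, α the opposite face; the hand of the oxazaborolidinium catalyst that gives 4 is assigned from the usual pre-transition-state model, and the other hand is equally available.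

## Route

Step 1
Reactants: 1 (E)-pent-2-enal
Product: 2 (1E,3E)-1-(triethylsilyloxy)penta-1,3-diene
Conditions: TESOTf, Et3N, Et2O, 0 °C to rt
Reagents that add atoms: triethylsilyl trifluoromethanesulfonate, CC[Si](CC)(CC)OS(=O)(=O)C(F)(F)F
Why: Soft enolisation (O-silylation, then γ-deprotonation) gives the silyl dienol ether; the E,E isomer should predominate, and Z isomers cannot reach the s-cis geometry, so they are spectators in step 2.

Step 2
Reactants: 2 (1E,3E)-1-(triethylsilyloxy)penta-1,3-diene; 3 2-methoxy-5-methyl-1,4-benzoquinone
Product: 4 cis-fused endo adduct (7-methoxy-4α,10β-dimethyl-1α-triethylsilyloxy-5βH-octalin-2,7-diene-6,9-dione)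
Conditions: (R)-o-tolyl diphenylprolinol oxazaborolidine·HNTf2 (20 mol%), CH2Cl2, −78 °C
Reagents that add atoms: none
Why: Lewis-acid-catalysed endo Diels–Alder reaction; the monodentate boron cation binds the more basic vinylogous-ester carbonyl, so the methyl-bearing diene terminus attacks the unsubstituted quinone carbon and the silyloxy carbon bonds to the methylated one (C1–C10, C4–C5). The endo transition state places C1–O and C4–CH3 cis to the ring B bonds and trans to C10–CH3 and C5–H, and the chiral cation shields one quinone face, setting the absolute configuration of C1, C4, C5 and C10.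

Step 3
Reactants: 4 cis-fused endo adduct
Product: 6 6α-hydroxy-7-oxo-Δ8 enone (ring A unchanged), via enol ether diol 5 (not isolated)
Conditions: i-Bu2AlH, CH2Cl2, −78 °C; then 1 M HCl, THF, 0 °C
Reagents that add atoms: water, O
Why: 1,2-Reduction of both carbonyls on the convex β face, then acid-induced loss of the C9 hydroxyl with hydrolysis of the enol ether (Stork–Danheiser-type carbonyl transposition), gives the C7 ketone conjugated to C8=C9. The C6 carbinol is α; C5 is no longer beside a ketone and cannot epimerise.

Step 4
Reactants: 6 6α-hydroxy-7-oxo-Δ8 enone; 7 trimethylsilylacetylene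
Product: 8 7β-(trimethylsilylethynyl)-6α,7α-diol
Conditions: n-BuLi, THF, −78 °C (7, 3 equiv); then 6, −78 to −40 °C
Reagents that add atoms: none
Why: 1,2-Addition of the lithium acetylide to the enone carbonyl; attack on the convex β face, anti to the C6 alkoxide of the lithium chelate, sets C7 with the alkyne β and the hydroxyl α.

Step 5
Reactants: 8 7β-(trimethylsilylethynyl)-6α,7α-diol
Product: 9 7α-hydroxy-6-ketone
Conditions: Dess–Martin periodinane, NaHCO3, CH2Cl2, 0 °C to rt
Reagents that add atoms: none
Why: Hypervalent-iodine oxidation of the only secondary alcohol; the tertiary propargylic hydroxyl is inert and the buffered medium should not epimerise C5.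

Step 6
Reactants: 9 7α-hydroxy-6-ketone
Product: 10 6β,7α-diol
Conditions: Me4NBH(OAc)3, MeCN/AcOH, −30 °C
Reagents that add atoms: none
Why: Hydroxyl-directed triacetoxyborohydride reduction: boron bound to the α C7 hydroxyl delivers hydride to the α face of C6, giving the β carbinol (trans diol); ketones without a neighbouring hydroxyl are not reduced by this reagent, so delivery is internal.

Step 7
Reactants: 10 6β,7α-diol
Product: 11 6β-tert-butyldimethylsilyl ether
Conditions: TBSOTf, 2,6-lutidine, CH2Cl2, −78 °C
Reagents that add atoms: tert-butyldimethylsilyl trifluoromethanesulfonate, CC(C)(C)[Si](C)(C)OS(=O)(=O)C(F)(F)F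
Why: Silylation of the secondary hydroxyl is much faster than that of the tertiary one at low temperature; this ether is the C6 protecting group up to step 20.

Step 8
Reactants: 11 6β-tert-butyldimethylsilyl ether
Product: 12 7α-tert-butyl carbonate
Conditions: LiHMDS, THF, −78 °C; Boc2O, −78 to −20 °C
Reagents that add atoms: di-tert-butyl dicarbonate, CC(C)(C)OC(=O)OC(=O)OC(C)(C)C
Why: Acylation of the tertiary lithium alkoxide; silyl migration from the secondary to the tertiary oxygen is uphill and slow at this temperature.

Step 9
Reactants: 12 7α-tert-butyl carbonate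
Product: 14 ring A enone (2-oxo-Δ3), via allylic hydroperoxide 13 (not isolated)
Conditions: O2, tetraphenylporphyrin (cat.), hν, CH2Cl2, 0 °C; then Ac2O, pyridine, DMAP, 0 °C to rt
Reagents that add atoms: dioxygen, O=O
Why: Schenck ene reaction of singlet oxygen on the convex β face of C2=C3 abstracts the pseudo-axial tertiary C4–H (the C1–H lies near the alkene plane and is geminal to oxygen), moving the alkene to C3=C4 with oxygen on C2. Acetylation and elimination of the hydroperoxide give the enone. C8=C9 has no allylic hydrogen and the silyl alkyne is inert.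

Step 10
Reactants: 14 ring A enone
Product: 16 7α,8α-cyclic carbonate with free 9β-hydroxyl, via 8β,9β-epoxide 15 (not isolated)
Conditions: dimethyldioxirane, acetone/CH2Cl2, −20 to 0 °C; evaporate; BF3·OEt2 (0.3 equiv), CH2Cl2, −78 to −40 °C
Reagents that add atoms: dimethyldioxirane, CC1(C)OO1
Why: In the half-chair with the C6 and C7 oxygen substituents equatorial, the β face of C8=C9 carries only the slim alkynyl group, so the electrophilic oxidant should give the β-epoxide and leave the electron-poor enone alone. The Lewis acid then induces 5-exo attack of the carbonate carbonyl oxygen on C8 with inversion and loss of isobutene (neighbouring-group opening of an epoxy tert-butyl carbonate). This sets C8–O α and C9–OH β.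

Step 11
Reactants: 16 7α,8α-cyclic carbonate with free 9β-hydroxyl
Product: 17 9β-triisopropylsilyl ether
Conditions: TIPSOTf, 2,6-lutidine, CH2Cl2, 0 °C to rt
Reagents that add atoms: triisopropylsilyl trifluoromethanesulfonate, CC(C)[Si](C(C)C)(C(C)C)OS(=O)(=O)C(F)(F)F
Why: Silyl triflate silylation of the hindered neopentylic carbinol; the most robust silyl group is placed on the oxygen that is released last.

Step 12
Reactants: 17 9β-triisopropylsilyl ether; 18 bis(pinacolato)diboron
Product: 19 4β-pinacolboryl 2-ketone
Conditions: CuCl (10 mol%), Xantphos (10 mol%), NaOtBu (10 mol%), MeOH (2 equiv), THF, rt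
Reagents that add atoms: none
Why: Copper-catalysed conjugate borylation of a β,β-disubstituted cyclohexenone (boryl-copper 1,4-addition, protonation at C3). In the cis-fused enone, boron enters C4 on the convex β face, anti to the axial C10–C9 bond and to C6 on the neighbouring C5, so it ends cis to the C10 methyl and C5–H. C5 is untouched, and the hindered silyl-capped alkyne should not react.

Step 13
Reactants: 19 4β-pinacolboryl 2-ketone
Product: 20 2α-alcohol
Conditions: NaBH4, CeCl3·7H2O, MeOH/THF, −78 °C
Reagents that add atoms: none
Why: Borohydride reduction of the only ketone; the low-basicity conditions limit silyl migration from C1–O, and the configuration at C2 is of no consequence.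

Step 14
Reactants: 20 2α-alcohol
Product: 21 2-O-phenyl thionocarbonate
Conditions: PhOC(S)Cl, pyridine, DMAP, CH2Cl2, rt
Reagents that add atoms: O-phenyl chlorothionoformate, ClC(=S)Oc1ccccc1
Why: Acylation of the only free hydroxyl to the radical precursor for deoxygenation.

Step 15
Reactants: 21 2-O-phenyl thionocarbonate
Product: 22 2-deoxy boronate (1α-triethylsilyl ether)
Conditions: Bu3SnH, AIBN, toluene, 90 °C
Reagents that add atoms: none
Why: Barton–McCombie deoxygenation; the secondary C2 radical has no fragmentation path (β-silyloxy and γ-boryl groups are inert) and stannyl radicals add only slowly to the hindered silyl alkyne.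

Step 16
Reactants: 22 2-deoxy boronate
Product: 23 1α-alcohol
Conditions: PPTS, MeOH/CH2Cl2, 0 °C to rt
Reagents that add atoms: none
Why: Acid-catalysed methanolysis removes the triethylsilyl ether selectively; the hindered tert-butyldimethylsilyl and triisopropylsilyl ethers, the boronate, the carbonate and the alkynyl silane are stable.

Step 17
Reactants: 23 1α-alcohol
Product: 24 fragmentation precursor: cis-fused 1α-mesyloxy-4β-pinacolboryl decalin
Conditions: MsCl, Et3N, CH2Cl2, 0 °C
Reagents that add atoms: methanesulfonyl chloride, CS(=O)(=O)Cl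
Why: Sulfonylation of the only free hydroxyl through sulfene; triethylamine does not form a boron ate complex, so the latent fragmentation is not triggered.

Step 18
Reactants: 24 fragmentation precursor
Product: 27 Z-1(10),E-4-cyclodecadiene 7,8-diol with C7 ethynyl, via methoxyboronate ate complex 25 (not isolated), via carbonate-protected silylalkynyl cyclodecadiene 26 (not isolated)
Conditions: NaOMe (1.5 equiv), THF, −20 to 0 °C; then MeOH, NaOMe (3 equiv), rt
Reagents that add atoms: none
Why: Methoxide adds to boron; in the ate complex the C4–B electron pair becomes the C4=C5 π bond, the C5–C10 σ pair becomes the C1=C10 π bond and mesylate leaves, a concerted seven-centre Grob fragmentation. The closest known reaction type is the boronate-triggered fragmentation of decalins that carry boron and a sulfonate in a 1,4 relationship, which gives cyclodeca-1,5-dienes. No ring is closed by bond formation: the ten-membered ring is released by cleaving the bond shared by the two six-membered rings, so no macrocyclisation entropy is paid. No stereocentre is created; C1, C4, C5 and C10 are converted into two alkene geometries. The step needs both the C4–B and C1–O bonds anti-periplanar to C5–C10, which is possible only in the cis-fused chair with both groups equatorial on ring A. In that chair C10–C9 is axial and C5–C6 equatorial to ring A, so C2 and C9 end cis (Z C1=C10) and C3 and C6 end trans (E C4=C5). The configurations that secure this are boron cis and mesylate trans to the C10 methyl, set in steps 12 and 2. The ring-flipped chair cannot fragment, and the syn-axial C15/C9 and peri C1–O/C9–O contacts of the reactive chair are relieved in the transition state. Excess methoxide in methanol then cleaves the cyclic carbonate (as dimethyl carbonate) and the alkynyl silane.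

Step 19
Reactants: 27 Z-1(10),E-4-cyclodecadiene 7,8-diol; 28 angelic acid ((Z)-2-methylbut-2-enoic acid)
Product: 29 8-angelate
Conditions: 2,4,6-trichlorobenzoyl chloride, Et3N, toluene, rt; then 27, DMAP, rt
Reagents that add atoms: none
Why: Yamaguchi esterification through the mixed anhydride acylates the secondary C8 hydroxyl (the tertiary C7 hydroxyl is inert) under conditions known to keep the Z geometry of angelates.

Step 20
Reactants: 29 8-angelate
Product: 30 6-alcohol
Conditions: HF·pyridine, pyridine, THF, 0 °C
Reagents that add atoms: none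
Why: Buffered fluoride cleaves the tert-butyldimethylsilyl ether well before the triisopropylsilyl ether; the weakly acidic medium avoids acyl migration and diene cyclisation.

Step 21
Reactants: 30 6-alcohol
Product: 31 α-methylene lactone (9-triisopropylsilyl ether)
Conditions: PdI2 (5 mol%), PBu3 (10 mol%), CO (3 atm), MeCN, 60 °C
Reagents that add atoms: carbon monoxide, [C-]#[O+]
Why: Palladium-catalysed cyclocarbonylation of a homopropargylic alcohol: the alkoxycarbonyl palladium species formed at the C6 oxygen adds across the alkyne with the acyl carbon on the internal carbon (five-membered closure), and protonolysis of the vinyl palladium gives the exocyclic methylene. C8 is esterified, C9 is silylated, and closure through the C7 hydroxyl would give a four-membered ring.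

Step 22
Reactants: 31 α-methylene lactone (9-triisopropylsilyl ether)
Product: 32 target
Conditions: HF·pyridine, THF, rt
Reagents that add atoms: none
Why: Fluoride-mediated desilylation under weakly acidic conditions, which the methylene lactone, the angelate and the diene should tolerate.

## Compound list

1 | (E)-pent-2-enal | CC/C=C/C=O | starting material
2 | (1E,3E)-1-(triethylsilyloxy)penta-1,3-diene | C/C=C/C=C/O[Si](CC)(CC)CC | intermediate
3 | 2-methoxy-5-methyl-1,4-benzoquinone | COC1=CC(=O)C(C)=CC1=O | starting material
4 | cis-fused endo adduct, 7-methoxy-4α,10β-dimethyl-1α-triethylsilyloxy-5βH-octalin-2,7-diene-6,9-dione | O=C2[C@@H]3[C@H](C)C=C[C@H](O[Si](CC)(CC)CC)[C@]3(C)C(=O)C=C2OC | intermediate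
5 | 6α,9α-diol of 4 (enol ether kept) | O[C@@H]2[C@@H]3[C@H](C)C=C[C@H](O[Si](CC)(CC)CC)[C@]3(C)[C@H](O)C=C2OC | intermediate (not isolated)
6 | 6α-hydroxy-7-oxo-Δ2,Δ8 octalin (1α-OTES, 4α-Me, 5βH, 10β-Me) | O[C@@H]2[C@@H]3[C@H](C)C=C[C@H](O[Si](CC)(CC)CC)[C@]3(C)C=CC2=O | intermediate
7 | trimethylsilylacetylene | C#C[Si](C)(C)C | starting material
8 | 7β-(trimethylsilylethynyl)-6α,7α-diol | O[C@@H]2[C@@H]3[C@H](C)C=C[C@H](O[Si](CC)(CC)CC)[C@]3(C)C=C[C@@]2(O)C#C[Si](C)(C)C | intermediate
9 | 7α-hydroxy-7β-(trimethylsilylethynyl)-6-ketone | O=C2[C@@H]3[C@H](C)C=C[C@H](O[Si](CC)(CC)CC)[C@]3(C)C=C[C@@]2(O)C#C[Si](C)(C)C | intermediate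
10 | 6β,7α-diol | O[C@H]2[C@@H]3[C@H](C)C=C[C@H](O[Si](CC)(CC)CC)[C@]3(C)C=C[C@@]2(O)C#C[Si](C)(C)C | intermediate
11 | 6β-OTBS, 7α-OH | CC(C)(C)[Si](C)(C)O[C@H]2[C@@H]3[C@H](C)C=C[C@H](O[Si](CC)(CC)CC)[C@]3(C)C=C[C@@]2(O)C#C[Si](C)(C)C | intermediate
12 | 6β-OTBS, 7α-OBoc | CC(C)(C)[Si](C)(C)O[C@H]2[C@@H]3[C@H](C)C=C[C@H](O[Si](CC)(CC)CC)[C@]3(C)C=C[C@@]2(OC(=O)OC(C)(C)C)C#C[Si](C)(C)C | intermediate
13 | 2β-hydroperoxy-Δ3 compound | CC(C)(C)[Si](C)(C)O[C@H]2[C@@H]3C(C)=C[C@@H](OO)[C@H](O[Si](CC)(CC)CC)[C@]3(C)C=C[C@@]2(OC(=O)OC(C)(C)C)C#C[Si](C)(C)C | intermediate (not isolated)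
14 | ring A enone (2-oxo-Δ3, 1α-OTES) | CC(C)(C)[Si](C)(C)O[C@H]2[C@@H]3C(C)=CC(=O)[C@H](O[Si](CC)(CC)CC)[C@]3(C)C=C[C@@]2(OC(=O)OC(C)(C)C)C#C[Si](C)(C)C | intermediate
15 | 8β,9β-epoxide of 14 | CC(C)(C)[Si](C)(C)O[C@H]2[C@@H]3C(C)=CC(=O)[C@H](O[Si](CC)(CC)CC)[C@]3(C)[C@H]4O[C@H]4[C@@]2(OC(=O)OC(C)(C)C)C#C[Si](C)(C)C | intermediate (not isolated)
16 | 7α,8α-cyclic carbonate, 9β-OH | CC(C)(C)[Si](C)(C)O[C@H]2[C@@H]3C(C)=CC(=O)[C@H](O[Si](CC)(CC)CC)[C@]3(C)[C@@H](O)[C@H](OC(=O)O4)[C@@]24C#C[Si](C)(C)C | intermediate
17 | 7α,8α-cyclic carbonate, 9β-OTIPS | CC(C)(C)[Si](C)(C)O[C@H]2[C@@H]3C(C)=CC(=O)[C@H](O[Si](CC)(CC)CC)[C@]3(C)[C@@H](O[Si](C(C)C)(C(C)C)C(C)C)[C@H](OC(=O)O4)[C@@]24C#C[Si](C)(C)C | intermediate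
18 | bis(pinacolato)diboron | CC1(C)OB(OC1(C)C)B1OC(C)(C)C(C)(C)O1 | starting material
19 | 4β-pinacolboryl-4α-methyl 2-ketone | CC(C)(C)[Si](C)(C)O[C@H]2[C@@H]3[C@@](C)(B5OC(C)(C)C(C)(C)O5)CC(=O)[C@H](O[Si](CC)(CC)CC)[C@]3(C)[C@@H](O[Si](C(C)C)(C(C)C)C(C)C)[C@H](OC(=O)O4)[C@@]24C#C[Si](C)(C)C | intermediate
20 | 2α-alcohol | CC(C)(C)[Si](C)(C)O[C@H]2[C@@H]3[C@@](C)(B5OC(C)(C)C(C)(C)O5)C[C@H](O)[C@H](O[Si](CC)(CC)CC)[C@]3(C)[C@@H](O[Si](C(C)C)(C(C)C)C(C)C)[C@H](OC(=O)O4)[C@@]24C#C[Si](C)(C)C | intermediate
21 | 2α-O-phenyl thionocarbonate | CC(C)(C)[Si](C)(C)O[C@H]2[C@@H]3[C@@](C)(B5OC(C)(C)C(C)(C)O5)C[C@H](OC(=S)Oc6ccccc6)[C@H](O[Si](CC)(CC)CC)[C@]3(C)[C@@H](O[Si](C(C)C)(C(C)C)C(C)C)[C@H](OC(=O)O4)[C@@]24C#C[Si](C)(C)C | intermediate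
22 | 2-deoxy boronate, 1α-OTES | CC(C)(C)[Si](C)(C)O[C@H]2[C@@H]3[C@@](C)(B5OC(C)(C)C(C)(C)O5)CC[C@H](O[Si](CC)(CC)CC)[C@]3(C)[C@@H](O[Si](C(C)C)(C(C)C)C(C)C)[C@H](OC(=O)O4)[C@@]24C#C[Si](C)(C)C | intermediate
23 | 1α-alcohol | CC(C)(C)[Si](C)(C)O[C@H]2[C@@H]3[C@@](C)(B5OC(C)(C)C(C)(C)O5)CC[C@H](O)[C@]3(C)[C@@H](O[Si](C(C)C)(C(C)C)C(C)C)[C@H](OC(=O)O4)[C@@]24C#C[Si](C)(C)C | intermediate
24 | cis-fused 1α-mesyloxy-4β-pinacolboryl decalin (6β-OTBS, 7α,8α-carbonate, 7β-silylethynyl, 9β-OTIPS) | CC(C)(C)[Si](C)(C)O[C@H]2[C@@H]3[C@@](C)(B5OC(C)(C)C(C)(C)O5)CC[C@H](OS(C)(=O)=O)[C@]3(C)[C@@H](O[Si](C(C)C)(C(C)C)C(C)C)[C@H](OC(=O)O4)[C@@]24C#C[Si](C)(C)C | intermediate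
25 | sodium methoxyboronate of 24 | [Na+].CC(C)(C)[Si](C)(C)O[C@H]2[C@@H]3[C@@](C)([B-]5(OC)OC(C)(C)C(C)(C)O5)CC[C@H](OS(C)(=O)=O)[C@]3(C)[C@@H](O[Si](C(C)C)(C(C)C)C(C)C)[C@H](OC(=O)O4)[C@@]24C#C[Si](C)(C)C | intermediate (not isolated)
26 | Z-1(10),E-4-cyclodecadiene, carbonate and alkynyl silane intact | CC(C)(C)[Si](C)(C)O[C@H]2/C=C(\C)CC/C=C(/C)[C@@H](O[Si](C(C)C)(C(C)C)C(C)C)[C@H](OC(=O)O4)[C@@]24C#C[Si](C)(C)C | intermediate (not isolated)
27 | Z-1(10),E-4-cyclodecadiene 7,8-diol, 6-OTBS, 9-OTIPS, 7-ethynyl | CC(C)(C)[Si](C)(C)O[C@H]2/C=C(\C)CC/C=C(/C)[C@@H](O[Si](C(C)C)(C(C)C)C(C)C)[C@H](O)[C@@]2(O)C#C | intermediate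
28 | angelic acid | C/C=C(/C)C(=O)O | starting material
29 | 8-angelate, 6-OTBS, 9-OTIPS | CC(C)(C)[Si](C)(C)O[C@H]2/C=C(\C)CC/C=C(/C)[C@@H](O[Si](C(C)C)(C(C)C)C(C)C)[C@H](OC(=O)/C(C)=C\C)[C@@]2(O)C#C | intermediate
30 | 8-angelate, 6-OH, 9-OTIPS | O[C@H]2/C=C(\C)CC/C=C(/C)[C@@H](O[Si](C(C)C)(C(C)C)C(C)C)[C@H](OC(=O)/C(C)=C\C)[C@@]2(O)C#C | intermediate
31 | 9-O-triisopropylsilyl ether of the target | C=C1C(=O)O[C@H]2/C=C(\C)CC/C=C(/C)[C@@H](O[Si](C(C)C)(C(C)C)C(C)C)[C@H](OC(=O)/C(C)=C\C)[C@@]12O | intermediate
32 | CNP0292337.1 | C=C1C(=O)O[C@H]2/C=C(\C)CC/C=C(/C)[C@@H](O)[C@H](OC(=O)/C(C)=C\C)[C@@]12O | target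

## Step count and least certain steps

Total: 22 steps. Longest linear sequence: 22 steps from 1 (3, 7, 18 and 28 are bought).

Step 12 (boron conjugate addition). The likely failures are incomplete facial selectivity at C4, slow addition to the hindered enone, or base-induced epimerisation at C1 beside the ketone. The fallback sets out from 17 and replaces conjugate addition by a stereospecific allylic substitution. Luche reduction (NaBH4, CeCl3·7H2O; hydride on the convex face) should give the 2α allylic alcohol F1. Methyl chloroformate and pyridine give the allylic methyl carbonate F2. Copper-catalysed γ-selective borylation (CuCl, Xantphos, KOtBu, B2pin2) is anti to the leaving group and should give the tertiary allylboronate F3 with boron β at C4. Diimide (2-nitrobenzenesulfonyl hydrazide, Et3N) then saturates C2=C3, and the route is rejoined at 22, with steps 13 to 15 left out.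

Step 9 (photo-oxygenation). The likely failures are a slow ene reaction of the disubstituted, inductively deactivated alkene, or hydrogen abstraction from C1 instead of C4. The fallback sets out from 12. mCPBA should epoxidise the more accessible C2=C3 alkene on the convex face (β-epoxide F4). Sodium benzeneselenolate opens it trans-diaxially at C3 (hydroxy selenide F5). Dess–Martin oxidation gives the α-phenylselanyl ketone F6, which can epimerise at C3. Oxidation with H2O2 and syn elimination of the selenoxide towards C4 returns to 14.

Step 18 (key step). The reactive chair is crowded (syn-axial C15/C9 and peri C1–O/C9–O contacts). If its population is too low, fragmentation is slow, and elimination of the mesylate from the ring-flipped chair or protodeboronation can compete. The fallback sets out from 23 and changes the nucleofuge: Tf2O and pyridine at −40 °C give the C1 triflate F7, used at once. With NaOMe at −78 °C the far better leaving group should let the fragmentation proceed through a small equilibrium share of the reactive chair. Warming in methanol completes carbonate and silane cleavage, and the route is rejoined at 27.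

Step 2 (cycloaddition). The likely failures are loss of regiocontrol if the catalyst binds the other carbonyl, or loss of enantiocontrol through a background reaction. The fallback sets out from 2 and 3. BF3·OEt2 promotes the same regiochemistry without asymmetric induction, and step 3 is run on the racemate. The C6 carbinol is then resolved with a lipase and vinyl acetate; the unwanted antipode would be removed as its acetate, the ent-6 acetate F8. Enantioenriched 6 re-enters the route at step 4.

Step 21 (cyclocarbonylation). The likely failures are competing carbonylation through the tertiary propargylic hydroxyl, or ionisation of the new allylic lactone C6–O bond by zerovalent palladium formed under CO. The fallback sets out from 30 and uses a radical ring closure. PhSeC(O)Cl and pyridine at 0 °C give the Se-phenyl selenocarbonate F9 at the C6 oxygen. Bu3SnH and AIBN generate the alkoxycarbonyl radical, which closes 5-exo onto the alkyne, and the route is rejoined at 31.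

## Further compounds

F1 | step 12 | 2α allylic alcohol (Δ3, 1α-OTES) | CC(C)(C)[Si](C)(C)O[C@H]2[C@@H]3C(C)=C[C@H](O)[C@H](O[Si](CC)(CC)CC)[C@]3(C)[C@@H](O[Si](C(C)C)(C(C)C)C(C)C)[C@H](OC(=O)O4)[C@@]24C#C[Si](C)(C)C
F2 | step 12 | 2α allylic methyl carbonate | CC(C)(C)[Si](C)(C)O[C@H]2[C@@H]3C(C)=C[C@H](OC(=O)OC)[C@H](O[Si](CC)(CC)CC)[C@]3(C)[C@@H](O[Si](C(C)C)(C(C)C)C(C)C)[C@H](OC(=O)O4)[C@@]24C#C[Si](C)(C)C
F3 | step 12 | tertiary allylboronate (4β-Bpin, Δ2) | CC(C)(C)[Si](C)(C)O[C@H]2[C@@H]3[C@@](C)(B5OC(C)(C)C(C)(C)O5)C=C[C@H](O[Si](CC)(CC)CC)[C@]3(C)[C@@H](O[Si](C(C)C)(C(C)C)C(C)C)[C@H](OC(=O)O4)[C@@]24C#C[Si](C)(C)C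
F4 | step 9 | 2β,3β-epoxide of 12 | CC(C)(C)[Si](C)(C)O[C@H]2[C@@H]3[C@H](C)[C@H]4O[C@H]4[C@H](O[Si](CC)(CC)CC)[C@]3(C)C=C[C@@]2(OC(=O)OC(C)(C)C)C#C[Si](C)(C)C
F5 | step 9 | 2β-hydroxy-3α-phenylselanyl compound | CC(C)(C)[Si](C)(C)O[C@H]2[C@@H]3[C@H](C)[C@H]([Se]c6ccccc6)[C@@H](O)[C@H](O[Si](CC)(CC)CC)[C@]3(C)C=C[C@@]2(OC(=O)OC(C)(C)C)C#C[Si](C)(C)C
F6 | step 9 | 3-phenylselanyl 2-ketone | CC(C)(C)[Si](C)(C)O[C@H]2[C@@H]3[C@H](C)[C@H]([Se]c6ccccc6)C(=O)[C@H](O[Si](CC)(CC)CC)[C@]3(C)C=C[C@@]2(OC(=O)OC(C)(C)C)C#C[Si](C)(C)C
F7 | step 18 | C1 triflate analogue of 24 | CC(C)(C)[Si](C)(C)O[C@H]2[C@@H]3[C@@](C)(B5OC(C)(C)C(C)(C)O5)CC[C@H](OS(=O)(=O)C(F)(F)F)[C@]3(C)[C@@H](O[Si](C(C)C)(C(C)C)C(C)C)[C@H](OC(=O)O4)[C@@]24C#C[Si](C)(C)C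
F8 | step 2 | ent-6 acetate | CC(=O)O[C@H]2[C@H]3[C@@H](C)C=C[C@@H](O[Si](CC)(CC)CC)[C@@]3(C)C=CC2=O
F9 | step 21 | Se-phenyl selenocarbonate of 30 at C6 | O=C([Se]c1ccccc1)O[C@H]2/C=C(\C)CC/C=C(/C)[C@@H](O[Si](C(C)C)(C(C)C)C(C)C)[C@H](OC(=O)/C(C)=C\C)[C@@]2(O)C#C
A1 | alternative 1 | 7-hydroxy methylene lactone, 8-OH, 9-OTBS | C=C1C(=O)O[C@H]2/C=C(\C)CC/C=C(/C)[C@@H](O[Si](C)(C)C(C)(C)C)[C@H](O)[C@@]12O
A2 | alternative 1 | ten-membered (6Z) trienyl acrylic acid, 8-OH, 9-OTBS | OC(=O)C(=C)/C1=C/C=C(\C)CC/C=C(/C)[C@@H](O[Si](C)(C)C(C)(C)C)[C@@H]1O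
A3 | alternative 2 | ten-membered C6 allylic alcohol with C11–C13 methylene | O[C@H]2/C=C(\C)CC/C=C(/C)[C@@H](O[Si](C)(C)C(C)(C)C)[C@H](OC(C)(C)O4)[C@@]24C(=C)CO[Si](C)(C)C(C)(C)C
A4 | alternative 2 | open-chain ynal | O=C[C@@]1(C(=C)CO[Si](C)(C)C(C)(C)C)OC(C)(C)O[C@H]1[C@H](O[Si](C)(C)C(C)(C)C)/C(C)=C\CCC#C
A5 | alternative 3 | protected cyclodecadiene with C7 silylethynyl | CC[Si](CC)(CC)O[C@H]2/C=C(\C)CC/C=C(/C)[C@@H](O[Si](C)(C)C(C)(C)C)[C@H](OC(C)(C)O4)[C@@]24C#C[Si](C)(C)C
A6 | alternative 3 | open-chain dienyl Z vinyl iodide | C=C/C(C)=C/[C@H](O[Si](CC)(CC)CC)[C@@]1(C#C[Si](C)(C)C)OC(C)(C)O[C@H]1[C@H](O[Si](C)(C)C(C)(C)C)/C(C)=C\I
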